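**Plan**

1. The target is cut first at the ether C–O bond between the tertiary C4 oxygen of the eudesmane half and the allylic C15 of the labdane half (tertiary alkoxide plus allylic bromide); the labdane half is isocupressic acid.
2. In the eudesmane half, ring B (C5–C6–C7–C8–C9–C10) shares C5–C10 with ring A and holds the quaternary C10. With a C6=C7 double bond it is a cyclohexene retron, so C8–C9 and C5–C10 are cut together to a diene C5=C6–C7=C8 (C7 carrying C11) and a dienophile C9=C10 whose C14 is raised to a formyl group, joined by the tether C1–C4.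
3. Forward, a linear trienal is built by acylation, Heck coupling, CBS reduction and α-methylenation; one intramolecular Diels–Alder reaction then closes rings A and B together.
4. The formyl group is then reduced to the C14 methyl, C6=C7 is hydrogenated, the C4 carbinol is converted by way of ketone and exocyclic alkene into the 4α tertiary alcohol, and the two halves are joined and deprotected.
5. Stereochemistry: the (R)-C4 carbinol from CBS reduction controls C5 and C10 in the cycloaddition and is later erased. C7 comes from α-face hydrogenation, the final C4 from α-face epoxidation, and the labdane centres and E-alkene from isocupressic acid.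

Key step: step 9

Remark: isocupressic acid ((13E)-15-hydroxylabda-8(17),13-dien-19-oic acid) is a catalogued natural product and is taken as a purchasable starting material; eudesmane numbering (C4 carbinol carbon, C5 and C10 ring fusion, C7 bearing C11, C14 on C10, C15 on C4) and labdane numbering are used throughout.

**Route**

Step 1
Reactants: 1 3-hydroxy-3-methylbutan-2-one
Product: 2 3-methyl-3-(triethylsilyloxy)butan-2-one
Conditions: TESOTf, 2,6-lutidine, CH2Cl2, −78 °C to 0 °C
Reagents that add atoms: triethylsilyl trifluoromethanesulfonate, CC[Si](CC)(CC)OS(=O)(=O)C(F)(F)F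
Why: Silyl ether formation with a silyl triflate and a hindered pyridine base should silylate the tertiary hydroxyl without enolising the ketone at low temperature.

Step 2
Reactants: 2 3-methyl-3-(triethylsilyloxy)butan-2-one
Product: 4 3-methyl-3-(triethylsilyloxy)but-1-en-2-yl trifluoromethanesulfonate, via lithium enolate 3 (not isolated)
Conditions: LiN(i-Pr)2, THF, −78 °C; then PhNTf2, −78 °C to 0 °C
Reagents that add atoms: LiN(i-Pr)2, [Li+].CC(C)[N-]C(C)C (lithium in 3 only); N-phenylbis(trifluoromethanesulfonimide), O=S(=O)(N(c1ccccc1)S(=O)(=O)C(F)(F)F)C(F)(F)F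
Why: The ketone has α-hydrogens only on its methyl group, so deprotonation gives a single enolate whose O-sulfonylation (enol triflate formation) should give the 1,1-disubstituted alkenyl triflate.

Step 3
Reactants: 5 methyl 6-chloro-6-oxohexanoate (methyl adipoyl chloride)
Product: 6 methyl 6-oxooct-7-enoate
Conditions: CH2=CHSnBu3, Pd(PPh3)4 (cat.), THF, 50 °C
Reagents that add atoms: tributyl(vinyl)stannane, C=C[Sn](CCCC)(CCCC)CCCC
Why: Stille acylation (palladium-catalysed coupling of an acid chloride with a vinylstannane) should give the vinyl ketone and leave the methyl ester untouched.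

Step 4
Reactants: 4 3-methyl-3-(triethylsilyloxy)but-1-en-2-yl trifluoromethanesulfonate; 6 methyl 6-oxooct-7-enoate
Product: 7 methyl (7E)-10-methyl-9-methylidene-6-oxo-10-(triethylsilyloxy)undec-7-enoate
Conditions: Pd(OAc)2 (cat.), PPh3, Et3N, DMF, 60 °C
Reagents that add atoms: none
Why: In this Heck reaction the alkenylpalladium species from the enol triflate should add to the unsubstituted β-carbon of the enone, and syn β-hydride elimination should give the (E)-dienone.

Step 5
Reactants: 7 methyl (7E)-10-methyl-9-methylidene-6-oxo-10-(triethylsilyloxy)undec-7-enoate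
Product: 8 methyl (6R,7E)-6-hydroxy-10-methyl-9-methylidene-10-(triethylsilyloxy)undec-7-enoate
Conditions: (S)-2-methyl-CBS-oxazaborolidine (cat.), catecholborane, toluene, −78 °C
Reagents that add atoms: none
Why: In this Corey–Bakshi–Shibata reduction the catalyst binds the ketone with the dienyl group as the large substituent and delivers hydride to one face, which should give the (R)-allylic alcohol; catecholborane at −78 °C should leave the ester and the diene alone.

Step 6
Reactants: 8 methyl (6R,7E)-6-hydroxy-10-methyl-9-methylidene-10-(triethylsilyloxy)undec-7-enoate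
Product: 9 methyl (6R,7E)-6-(benzyloxy)-10-methyl-9-methylidene-10-(triethylsilyloxy)undec-7-enoate
Conditions: 2-benzyloxy-1-methylpyridinium triflate, MgO, PhCF3, 83 °C
Reagents that add atoms: 2-benzyloxy-1-methylpyridinium trifluoromethanesulfonate, C[n+]1ccccc1OCc1ccccc1.[O-]S(=O)(=O)C(F)(F)F
Why: The Dudley reagent transfers a benzyl group under neutral conditions (O-benzylation), so the methyl ester, the silyl ether and the carbinol stereocenter should not be disturbed.

Step 7
Reactants: 9 methyl (6R,7E)-6-(benzyloxy)-10-methyl-9-methylidene-10-(triethylsilyloxy)undec-7-enoate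
Product: 10 (6R,7E)-6-(benzyloxy)-10-methyl-9-methylidene-10-(triethylsilyloxy)undec-7-enal
Conditions: i-Bu2AlH, CH2Cl2, −78 °C; aq. potassium sodium tartrate
Reagents that add atoms: none
Why: Partial reduction of a methyl ester by i-Bu2AlH at −78 °C should stop at the aluminium hemiacetal, which releases the aldehyde on work-up.

Step 8
Reactants: 10 (6R,7E)-6-(benzyloxy)-10-methyl-9-methylidene-10-(triethylsilyloxy)undec-7-enal
Product: 11 (6R,7E)-6-(benzyloxy)-10-methyl-2,9-dimethylidene-10-(triethylsilyloxy)undec-7-enal
Conditions: 37% aq. CH2O, pyrrolidine (cat.), propionic acid (cat.), i-PrOH, 45 °C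
Reagents that add atoms: formaldehyde, C=O
Why: Amine-catalysed Mannich condensation with formaldehyde and loss of the amine (organocatalytic α-methylenation of an aldehyde) should install the 2-alkylacrolein dienophile, adding C9, under almost neutral conditions; the product is used directly.

Step 9
Reactants: 11 (6R,7E)-6-(benzyloxy)-10-methyl-2,9-dimethylidene-10-(triethylsilyloxy)undec-7-enal
Product: 12 4α-benzyloxy-11-(triethylsilyloxy)-15-noreudesm-6-en-14-al (trans-fused octalin, 5α-H, 10β-CHO)
Conditions: Me2AlCl, CH2Cl2, −78 °C to −30 °C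
Reagents that add atoms: none
Why: Me2AlCl binds the formyl oxygen of the 2-alkylacrolein unit and lowers its LUMO, so that the tethered (E)-diene adds across C9=C10 in a concerted but asynchronous [4+2] cycloaddition in which C8–C9 (diene terminus to the unsubstituted acrolein β-carbon) runs ahead of C5–C10. The closest known reaction type is the Lewis-acid-promoted type 1 intramolecular Diels–Alder reaction of 1,7,9-decatrienes that carry the activating carbonyl on the internal dienophile carbon, which gives trans-fused decalins with an angular carbonyl group. Ring B is closed as the cyclohexene of the cycloaddition itself (bonds C8–C9 and C5–C10, new alkene C6=C7), and ring A is closed at the same time as the six-membered ring defined by the tether C1–C4 through the C5–C10 bond. C10 (quaternary) and C5 are set together: the formyl group should sit endo under the diene, which puts the tether anti and gives the trans ring fusion with C5–H opposite to the angular formyl group, and the absolute sense of both should come from the (R)-C4 stereocenter, whose benzyloxy group stays equatorial in the chair-like tether to avoid a 1,3-diaxial contact with the aluminium-bound formyl group. The step needs endo over exo selectivity and one π-face, which Lewis acid activation at low temperature and the C4 substituent should secure; the regiochemistry is fixed by the tether and coincides with the electronic preference of a 2-substituted diene for a 2-alkylacrolein.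

Step 10
Reactants: 12 4α-benzyloxy-11-(triethylsilyloxy)-15-noreudesm-6-en-14-al
Product: 14 4α-benzyloxy-11-(triethylsilyloxy)-15-noreudesm-6-ene, via tosylhydrazone 13 (not isolated)
Conditions: TsNHNH2, THF, 50 °C; then catecholborane, CHCl3, 0 °C to rt; then NaOAc·3H2O, reflux
Reagents that add atoms: p-toluenesulfonohydrazide, Cc1ccc(cc1)S(=O)(=O)NN (in 13 only)
Why: Reduction of the tosylhydrazone with catecholborane, then base-induced loss of sulfinate and N2 (Kabalka variant of the Caglioti reduction), should turn the angular formyl group into the C14 methyl group and spare the silyl ether, the benzyl ether and the alkene.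

Step 11
Reactants: 14 4α-benzyloxy-11-(triethylsilyloxy)-15-noreudesm-6-ene
Product: 15 11-(triethylsilyloxy)-15-noreudesman-4α-ol (5α-H, 7α-H, 10β-CH3)
Conditions: H2 (1 atm), 10% Pd/C, EtOAc, rt
Reagents that add atoms: none
Why: Heterogeneous hydrogenation should add hydrogen to C6=C7 from the α-face, opposite to the axial C10 methyl group, which sets C7 with the side chain β (equatorial), and the same catalyst should hydrogenolyse the benzyl ether; the silyl ether is a poor leaving group for allylic hydrogenolysis.

Step 12
Reactants: 15 11-(triethylsilyloxy)-15-noreudesman-4α-ol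
Product: 16 11-(triethylsilyloxy)-15-noreudesman-4-one
Conditions: Dess–Martin periodinane, CH2Cl2, rt
Reagents that add atoms: none
Why: Dess–Martin oxidation of the secondary alcohol should give the ketone, whose epimerisable C5 keeps the more stable trans ring fusion.

Step 13
Reactants: 16 11-(triethylsilyloxy)-15-noreudesman-4-one
Product: 17 11-(triethylsilyloxy)eudesm-4(15)-ene (β-eudesmol triethylsilyl ether)
Conditions: Ph3PCH3Br, KOt-Bu, toluene, 80 °C
Reagents that add atoms: methyltriphenylphosphonium bromide, C[P+](c1ccccc1)(c1ccccc1)c1ccccc1.[Br-]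
Why: Wittig methylenation of the hindered ketone should install C15 as the exocyclic methylene, and any base-mediated equilibration at C5 favours the trans-fused isomer.

Step 14
Reactants: 17 11-(triethylsilyloxy)eudesm-4(15)-ene
Product: 18 4α,15-epoxy-11-(triethylsilyloxy)eudesmane
Conditions: dimethyldioxirane, acetone, 0 °C
Reagents that add atoms: dimethyldioxirane, CC1(C)OO1
Why: Dioxirane epoxidation should take place on the α-face of the exocyclic alkene because the β-face is blocked by the 1,3-diaxial C10 methyl group, which places the oxygen α (equatorial) at C4.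

Step 15
Reactants: 18 4α,15-epoxy-11-(triethylsilyloxy)eudesmane
Product: 19 11-(triethylsilyloxy)eudesman-4α-ol (cryptomeridiol 11-triethylsilyl ether)
Conditions: LiAlH4, THF, reflux
Reagents that add atoms: none
Why: Hydride should open the spiro-epoxide by SN2 attack at the primary carbon (reductive epoxide opening), so that C15 becomes the β-methyl group and the tertiary 4α-hydroxyl keeps the configuration set in step 14.

Step 16
Reactants: 20 isocupressic acid
Product: 21 2-(trimethylsilyl)ethyl (13E)-15-hydroxylabda-8(17),13-dien-19-oate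
Conditions: Me3SiCH2CH2OC(=NH)CCl3, toluene, 100 °C
Reagents that add atoms: 2-(trimethylsilyl)ethyl 2,2,2-trichloroacetimidate, C[Si](C)(C)CCOC(=N)C(Cl)(Cl)Cl
Why: The carboxylic acid protonates the trichloroacetimidate and is alkylated at oxygen (imidate esterification), which should work for the hindered axial acid and leave the allylic alcohol, which is not acidic enough to activate the reagent, free.

Step 17
Reactants: 21 2-(trimethylsilyl)ethyl (13E)-15-hydroxylabda-8(17),13-dien-19-oate
Product: 22 2-(trimethylsilyl)ethyl (13E)-15-bromolabda-8(17),13-dien-19-oate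
Conditions: CBr4, PPh3, CH2Cl2, 0 °C
Reagents that add atoms: carbon tetrabromide, BrC(Br)(Br)Br
Why: The Appel reaction should convert the primary allylic alcohol into the bromide by SN2 displacement of the oxyphosphonium group, keeping the E-alkene and the position of the double bond.

Step 18
Reactants: 19 11-(triethylsilyloxy)eudesman-4α-ol; 22 2-(trimethylsilyl)ethyl (13E)-15-bromolabda-8(17),13-dien-19-oate
Product: 24 2-(trimethylsilyl)ethyl ester 11-triethylsilyl ether of the target, via potassium alkoxide 23 (not isolated)
Conditions: KH, 18-crown-6 (cat.), THF, 0 °C; then 22, Bu4NI (cat.), 0 °C to rt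
Reagents that add atoms: KH, [K+].[H-] (potassium in 23 only)
Why: In this Williamson ether synthesis the potassium alkoxide of the tertiary alcohol, made more reactive by the crown ether, should displace the primary allylic bromide by SN2; the ester has no α-hydrogen and is too hindered for acyl transfer, and no stereocenter is touched.

Step 19
Reactants: 24 2-(trimethylsilyl)ethyl ester 11-triethylsilyl ether of the target
Product: 25 target (CNP0156875.1)
Conditions: Bu4NF, THF, rt to 45 °C; aq. citric acid work-up
Reagents that add atoms: none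
Why: Fluoride attacks silicon in both protecting groups (fluoride-mediated desilylation): the tertiary silyl ether is cleaved and the 2-(trimethylsilyl)ethyl ester fragments to carboxylate, ethene and fluorotrimethylsilane, which should free the hindered acid without conditions that could ionise the tertiary allylic ether.

**Compound list**

1 | 3-hydroxy-3-methylbutan-2-one | CC(=O)C(C)(C)O | starting material
2 | 3-methyl-3-(triethylsilyloxy)butan-2-one | CC(=O)C(C)(C)O[Si](CC)(CC)CC | intermediate
3 | lithium 3-methyl-3-(triethylsilyloxy)but-1-en-2-olate | [Li+].[O-]C(=C)C(C)(C)O[Si](CC)(CC)CC | intermediate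
4 | 3-methyl-3-(triethylsilyloxy)but-1-en-2-yl trifluoromethanesulfonate | C=C(OS(=O)(=O)C(F)(F)F)C(C)(C)O[Si](CC)(CC)CC | intermediate
5 | methyl 6-chloro-6-oxohexanoate (methyl adipoyl chloride) | COC(=O)CCCCC(=O)Cl | starting material
6 | methyl 6-oxooct-7-enoate | COC(=O)CCCCC(=O)C=C | intermediate
7 | methyl (7E)-10-methyl-9-methylidene-6-oxo-10-(triethylsilyloxy)undec-7-enoate | COC(=O)CCCCC(=O)/C=C/C(=C)C(C)(C)O[Si](CC)(CC)CC | intermediate
8 | methyl (6R,7E)-6-hydroxy-10-methyl-9-methylidene-10-(triethylsilyloxy)undec-7-enoate | COC(=O)CCCC[C@@H](O)/C=C/C(=C)C(C)(C)O[Si](CC)(CC)CC | intermediate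
9 | methyl (6R,7E)-6-(benzyloxy)-10-methyl-9-methylidene-10-(triethylsilyloxy)undec-7-enoate | COC(=O)CCCC[C@@H](OCc1ccccc1)/C=C/C(=C)C(C)(C)O[Si](CC)(CC)CC | intermediate
10 | (6R,7E)-6-(benzyloxy)-10-methyl-9-methylidene-10-(triethylsilyloxy)undec-7-enal | O=CCCCC[C@@H](OCc1ccccc1)/C=C/C(=C)C(C)(C)O[Si](CC)(CC)CC | intermediate
11 | (6R,7E)-6-(benzyloxy)-10-methyl-2,9-dimethylidene-10-(triethylsilyloxy)undec-7-enal | O=CC(=C)CCC[C@@H](OCc1ccccc1)/C=C/C(=C)C(C)(C)O[Si](CC)(CC)CC | intermediate
12 | 4α-benzyloxy-11-(triethylsilyloxy)-15-noreudesm-6-en-14-al (trans-fused, 5α-H, 10β-CHO) | c1ccccc1CO[C@@H]1CCC[C@]2(C=O)CCC(C(C)(C)O[Si](CC)(CC)CC)=C[C@H]21 | intermediate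
13 | N-tosylhydrazone of aldehyde 12 | c1ccccc1CO[C@@H]1CCC[C@]2(/C=N/NS(=O)(=O)c3ccc(C)cc3)CCC(C(C)(C)O[Si](CC)(CC)CC)=C[C@H]21 | intermediate
14 | 4α-benzyloxy-11-(triethylsilyloxy)-15-noreudesm-6-ene | c1ccccc1CO[C@@H]1CCC[C@]2(C)CCC(C(C)(C)O[Si](CC)(CC)CC)=C[C@H]21 | intermediate
15 | 11-(triethylsilyloxy)-15-noreudesman-4α-ol | O[C@@H]1CCC[C@]2(C)CC[C@@H](C(C)(C)O[Si](CC)(CC)CC)C[C@H]21 | intermediate
16 | 11-(triethylsilyloxy)-15-noreudesman-4-one | O=C1CCC[C@]2(C)CC[C@@H](C(C)(C)O[Si](CC)(CC)CC)C[C@H]21 | intermediate
17 | 11-(triethylsilyloxy)eudesm-4(15)-ene (β-eudesmol triethylsilyl ether) | C=C1CCC[C@]2(C)CC[C@@H](C(C)(C)O[Si](CC)(CC)CC)C[C@H]21 | intermediate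
18 | 4α,15-epoxy-11-(triethylsilyloxy)eudesmane | C1O[C@@]12CCC[C@]3(C)CC[C@@H](C(C)(C)O[Si](CC)(CC)CC)C[C@H]32 | intermediate
19 | 11-(triethylsilyloxy)eudesman-4α-ol (cryptomeridiol 11-triethylsilyl ether) | O[C@]1(C)CCC[C@]2(C)CC[C@@H](C(C)(C)O[Si](CC)(CC)CC)C[C@H]21 | intermediate
20 | isocupressic acid, (13E)-15-hydroxylabda-8(17),13-dien-19-oic acid | C=C1CC[C@@H]2[C@](C)(CCC[C@]2(C)C(=O)O)[C@H]1CC/C(C)=C/CO | starting material
21 | 2-(trimethylsilyl)ethyl (13E)-15-hydroxylabda-8(17),13-dien-19-oate | C=C1CC[C@@H]2[C@](C)(CCC[C@]2(C)C(=O)OCC[Si](C)(C)C)[C@H]1CC/C(C)=C/CO | intermediate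
22 | 2-(trimethylsilyl)ethyl (13E)-15-bromolabda-8(17),13-dien-19-oate | C=C1CC[C@@H]2[C@](C)(CCC[C@]2(C)C(=O)OCC[Si](C)(C)C)[C@H]1CC/C(C)=C/CBr | intermediate
23 | potassium alkoxide of 19 | [K+].[O-][C@]1(C)CCC[C@]2(C)CC[C@@H](C(C)(C)O[Si](CC)(CC)CC)C[C@H]21 | intermediate
24 | 2-(trimethylsilyl)ethyl ester 11-triethylsilyl ether of the target | C=C1CC[C@@H]2[C@](C)(CCC[C@]2(C)C(=O)OCC[Si](C)(C)C)[C@H]1CC/C(C)=C/CO[C@]1(C)CCC[C@]2(C)CC[C@@H](C(C)(C)O[Si](CC)(CC)CC)C[C@H]21 | intermediate
25 | target, 15-O-(11-hydroxyeudesman-4α-yl)isocupressic acid | C=C1CC[C@@H]2[C@](C)(CCC[C@]2(C)C(=O)O)[C@H]1CC/C(C)=C/CO[C@]1(C)CCC[C@]2(C)CC[C@@H](C(C)(C)O)C[C@H]21 | target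

**Step count and risks**

Total steps: 19. Longest linear sequence: 16 steps (steps 1, 2, 4 to 15, 18 and 19).

Steps most likely to fail:

Step 9. The Lewis acid may ionise the tertiary dienylic silyl ether or polymerise the enal, and an uncatalysed background reaction may erode the endo preference and with it the trans ring fusion. Fallback: setting out from ester 9, α-methylenation (LiN(i-Pr)2, then dimethylmethyleneammonium iodide, then MeI and NaHCO3) would give the more robust acrylate methyl (6R,7E)-6-(benzyloxy)-10-methyl-2,9-dimethylidene-10-(triethylsilyloxy)undec-7-enoate F1. F1 would be cyclised thermally, without any Lewis acid (toluene, BHT, 160 °C, sealed tube), to the trans-fused angular ester methyl 4α-benzyloxy-11-(triethylsilyloxy)-15-noreudesm-6-en-14-oate F2. Reduction of F2 with i-Bu2AlH at −78 °C would come back to the route at aldehyde 12.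

Step 18. The hindered tertiary alkoxide may react slowly, so that base-induced elimination of HBr from the allylic bromide and SN2′ attack compete with substitution. Fallback: setting out from alcohol 21, acylation with methyl chloroformate and pyridine would give 2-(trimethylsilyl)ethyl (13E)-15-(methoxycarbonyloxy)labda-8(17),13-dien-19-oate F3. F3 would be ionised by Pd(PPh3)4 to the π-allyl complex and captured at its primary terminus by the zinc alkoxide made from 19 and Et2Zn (palladium-catalysed allylic etherification), which comes back to the route at 24.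

Step 11. Palladium may hydrogenolyse the allylic C11–O bond or move the double bond before reduction, and the facial selectivity at C7 may be incomplete. Fallback: setting out from 14, hydrogen-atom-transfer hydrogenation (Mn(dpm)3 (cat.), PhSiH3, t-BuOOH, i-PrOH, rt) would reduce C6=C7 through the tertiary C7 radical, which takes up hydrogen on the axial α-face and leaves the side chain equatorial, giving the saturated benzyl ether 4α-benzyloxy-11-(triethylsilyloxy)-15-noreudesmane F4. Hydrogenolysis of F4 (H2, 10% Pd/C, EtOAc), which no longer has an allylic C–O bond, comes back to the route at 15.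

**Further compounds**

F1 | step 9 | methyl (6R,7E)-6-(benzyloxy)-10-methyl-2,9-dimethylidene-10-(triethylsilyloxy)undec-7-enoate | COC(=O)C(=C)CCC[C@@H](OCc1ccccc1)/C=C/C(=C)C(C)(C)O[Si](CC)(CC)CC
F2 | step 9 | methyl 4α-benzyloxy-11-(triethylsilyloxy)-15-noreudesm-6-en-14-oate (trans-fused) | c1ccccc1CO[C@@H]1CCC[C@]2(C(=O)OC)CCC(C(C)(C)O[Si](CC)(CC)CC)=C[C@H]21
F3 | step 18 | 2-(trimethylsilyl)ethyl (13E)-15-(methoxycarbonyloxy)labda-8(17),13-dien-19-oate | C=C1CC[C@@H]2[C@](C)(CCC[C@]2(C)C(=O)OCC[Si](C)(C)C)[C@H]1CC/C(C)=C/COC(=O)OC
F4 | step 11 | 4α-benzyloxy-11-(triethylsilyloxy)-15-noreudesmane | c1ccccc1CO[C@@H]1CCC[C@]2(C)CC[C@@H](C(C)(C)O[Si](CC)(CC)CC)C[C@H]21
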